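**Retrosynthetic overview**

1. Target 20 ⇐ hexa-O-benzyl ether 19 by global hydrogenolysis.
2. 19 ⇐ trans-β-lactone 12 + aryne 18: the flavanone pyranone ring (O1–C2–C3–C4–C4a–C8a) is made by a 4→6 ring expansion in which the two aryne carbons (future C8a and C4a) enter the acyl C4–O1 bond of an oxetan-2-one built from O1, C2, C3 and C4. Enabling feature: the O1–C2–C3–C4(=O) chain is a β-hydroxy-acid unit that can be tied into a β-lactone carrying both aryl groups and the C2 configuration. The 5-oxygen next to C4a polarises the 3-alkoxyaryne so that O1 ends on C8a and the acyl carbon on C4a.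
3. 12 ⇐ (3R)-β-hydroxy acid 11 ⇐ asymmetric transfer hydrogenation of β-keto ester 9 ⇐ arylacetate 7 + aroyl chloride 8.
4. 7 ⇐ 3'-bromoflavone 5 (Pd/zinc-enolate coupling) ⇐ chalcone 4 ⇐ aldehyde 2 + acetophenone 3; aryne precursor 17 ⇐ phenol 13.
5. Ring order: flavone pyranone (step 3), oxetanone (step 8), flavanone pyranone by expansion (step 11).

Key step: step 11

Remark: C3 is α to C4=O and is taken to be configurationally labile, settling in the trans (2R,3S) arrangement, so the route fixes only C2; intermediates 10 and 11 are carried as C2-epimer mixtures of uniform (3R) configuration.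

**Route**

Step 1
Reactants: 1 3-bromo-4-hydroxybenzaldehyde
Product: 2 4-(benzyloxy)-3-bromobenzaldehyde
Conditions: BnBr, K2CO3, DMF, rt
Reagents that add atoms: benzyl bromide, BrCc1ccccc1
Why: Williamson ether synthesis, in which the phenoxide (acidified by the para-formyl group) is alkylated by benzyl bromide (SN2); no stereocentre is involved.

Step 2
Reactants: 2 4-(benzyloxy)-3-bromobenzaldehyde; 3 1-[2,4-bis(benzyloxy)-6-hydroxyphenyl]ethan-1-one
Product: 4 (E)-1-[2,4-bis(benzyloxy)-6-hydroxyphenyl]-3-[4-(benzyloxy)-3-bromophenyl]prop-2-en-1-one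
Conditions: KOH (50% aq), EtOH, rt; dilute HCl work-up
Reagents that add atoms: none
Why: Claisen–Schmidt (crossed aldol) condensation, in which the acetophenone enolate adds to the non-enolisable aldehyde and E1cB dehydration gives the conjugated (E)-2'-hydroxychalcone, benzyl ethers and aryl bromide being inert to aqueous KOH.

Step 3
Reactants: 4 (E)-2'-hydroxychalcone
Product: 5 5,7-bis(benzyloxy)-2-[4-(benzyloxy)-3-bromophenyl]-4H-chromen-4-one
Conditions: I2 (10 mol%), DMSO, 130 °C
Reagents that add atoms: none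
Why: Iodine-catalysed oxidative cyclisation in DMSO (6-endo oxa-Michael closure of the 2'-phenol, α-iodination and HI elimination, DMSO reoxidising HI) is the standard chalcone-to-flavone conversion and tolerates benzyl ethers and the aryl bromide.

Step 4
Reactants: 5 3'-bromoflavone; 6 (2-ethoxy-2-oxoethyl)zinc bromide (Reformatsky reagent, commercial solution or fresh from ethyl bromoacetate and zinc)
Product: 7 ethyl 2-{2-(benzyloxy)-5-[5,7-bis(benzyloxy)-4-oxo-4H-chromen-2-yl]phenyl}acetate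
Conditions: Pd2(dba)3 (2.5 mol%), Q-Phos (5 mol%), THF, 60 °C
Reagents that add atoms: none
Why: Palladium-catalysed Negishi-type coupling of a Reformatsky (zinc ester enolate) reagent with an aryl bromide installs the acetate side chain under neutral conditions that leave the chromone untouched, the bulky electron-rich phosphine coping with the ortho-benzyloxy group.

Step 5
Reactants: 7 arylacetate; 8 4-(benzyloxy)benzoyl chloride
Product: 9 ethyl 3-[4-(benzyloxy)phenyl]-2-{2-(benzyloxy)-5-[5,7-bis(benzyloxy)-4-oxo-4H-chromen-2-yl]phenyl}-3-oxopropanoate (racemic, keto/enol)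
Conditions: LiHMDS (2.2 equiv), THF, −78 °C; then 8, −78 → −20 °C; aq NH4Cl
Reagents that add atoms: none
Why: Crossed Claisen C-acylation, in which the lithium ester enolate is acylated by the aroyl chloride and the second equivalent of base stores the more acidic β-keto ester as its enolate, preventing double acylation; the new α-centre is racemic and labile.

Step 6
Reactants: 9 β-keto ester
Product: 10 ethyl (3R)-3-[4-(benzyloxy)phenyl]-2-{2-(benzyloxy)-5-[5,7-bis(benzyloxy)-4-oxo-4H-chromen-2-yl]phenyl}-3-hydroxypropanoate (C2 epimers)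
Conditions: RuCl[(R,R)-TsDPEN](p-cymene) (2 mol%), HCO2H/Et3N 5:2, DMF, 35 °C
Reagents that add atoms: none
Why: Noyori–Ikariya asymmetric transfer hydrogenation with dynamic kinetic resolution, in which hydride is delivered to the aryl ketone in the CH/π-organised Ru–H/N–H transition state so that the (R,R)-catalyst should set the benzylic carbinol as (R), while the acidic α-centre epimerises freely and its configuration is immaterial.

Step 7
Reactants: 10 (3R)-β-hydroxy ester
Product: 11 (3R)-3-[4-(benzyloxy)phenyl]-2-{2-(benzyloxy)-5-[5,7-bis(benzyloxy)-4-oxo-4H-chromen-2-yl]phenyl}-3-hydroxypropanoic acid (C2 epimers)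
Conditions: LiOH, THF/H2O 3:1, 0 °C; cold 0.5 M HCl to pH 4
Reagents that add atoms: lithium hydroxide, [Li+].[OH-]
Why: Saponification of the ethyl ester at 0 °C with cautious acidification should give the β-hydroxy acid, the low temperature suppressing retro-aldol cleavage and leaving the carbinol centre untouched.

Step 8
Reactants: 11 (3R)-β-hydroxy acid
Product: 12 (3S,4R)-4-[4-(benzyloxy)phenyl]-3-{2-(benzyloxy)-5-[5,7-bis(benzyloxy)-4-oxo-4H-chromen-2-yl]phenyl}oxetan-2-one (trans; any cis C3 epimer is carried along)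
Conditions: BOPCl, Et3N, CH2Cl2, 0 °C → rt; Et3N-deactivated silica plug, used at once
Reagents that add atoms: none
Why: Carboxyl-selective activation as the mixed phosphinic anhydride and 4-exo-trig attack of the β-hydroxyl (β-lactonisation) close the oxetan-2-one with retention at C4, since the carbinol C–O bond is never broken, the α-centre settling mainly trans to the C4 aryl group.

Step 9
Reactants: 13 3,5-bis(benzyloxy)phenol
Product: 14 3,5-bis(benzyloxy)-2-bromophenol
Conditions: NBS, i-Pr2NH (10 mol%), CH2Cl2, 0 °C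
Reagents that add atoms: N-bromosuccinimide, O=C1CCC(=O)N1Br
Why: Amine-mediated ortho-selective electrophilic bromination of a phenol (N-bromoamine delivered by hydrogen bonding to OH) should brominate one of the two equivalent positions between OH and OBn in preference to the position between the two benzyloxy groups.

Step 10
Reactants: 14 3,5-bis(benzyloxy)-2-bromophenol
Product: 17 3,5-bis(benzyloxy)-2-(trimethylsilyl)phenyl trifluoromethanesulfonate, via aryl trimethylsilyl ether 15 (not isolated), via lithium 2-silylphenoxide 16 (not isolated)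
Conditions: HMDS, THF, 65 °C, evaporate; n-BuLi, THF, −78 °C; Tf2O, −78 °C → rt
Reagents that add atoms: hexamethyldisilazane, C[Si](C)(C)N[Si](C)(C)C; trifluoromethanesulfonic anhydride, O=S(=O)(OS(=O)(=O)C(F)(F)F)C(F)(F)F
Why: Standard one-pot route to o-silylaryl triflate aryne precursors from o-bromophenols (O-silylation, bromine–lithium exchange with anionic 1,3-O→C silyl shift, i.e. retro-Brook rearrangement, then O-triflation), the exchange being much faster than benzylic deprotonation at −78 °C.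

Step 11
Reactants: 12 trans-β-lactone; 17 silylaryl triflate
Product: 19 (2R,3S)-5,7-bis(benzyloxy)-2-[4-(benzyloxy)phenyl]-3-{2-(benzyloxy)-5-[5,7-bis(benzyloxy)-4-oxo-4H-chromen-2-yl]phenyl}chroman-4-one, via 3,5-bis(benzyloxy)benzyne 18 (not isolated)
Conditions: CsF (4 equiv), MeCN/toluene 1:1, 0 °C → rt, 17 (2 equiv) added over 3 h; AcOH quench (cat. AcOH/NaOAc to equilibrate C3 if needed)
Reagents that add atoms: none
Why: Proposed new method: fluoride unmasks aryne 18 from 17; the endocyclic oxygen of the strained oxetan-2-one (or, after reversible fluoride opening to the C2-alkoxide/acyl fluoride, the alkoxide itself) adds to the aryne, and the aryl anion so formed attacks the adjacent acyl carbon, so that the C4–O1 bond is exchanged for C8a–O1 and C4a–C4 and the four-membered ring grows by the two aryne carbons with release of about 23 kcal/mol of strain. The closest known reaction types are aryne σ-insertions into acyl–heteroatom bonds (N–C(O) of amides and ureas, the O–C(O) unit of carboxylic acids giving o-hydroxyaryl ketones, salicylates giving xanthones) and the acyl-alkylation of β-keto esters. The six-membered ring closes by intramolecular acyl transfer to the aryl carbanion (attack of C4a on C4, 6-exo-trig in the relay pathway, or collapse of a four-centre oxonium/aryl-anion pair in the direct one). No new stereocentre is created: C2 keeps its O1–C2 bond and its (R) configuration from step 6, and C3, α to the new aryl ketone, is carried over as trans from 12 or equilibrates to the trans (3S) isomer with both aryl groups equatorial. The step needs regioselective O-addition to the unsymmetrical aryne, which the 3-benzyloxy group secures by sending the nucleophile to the distal carbon and placing the carbanion next to OBn (the future C4a), and O- over C-reactivity of the lactone, favoured by weakly basic fluoride conditions under which the lactone should not be enolised.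

Step 12
Reactants: 19 hexa-O-benzyl ether
Product: 20 (2R,3S)-5,7-dihydroxy-2-(4-hydroxyphenyl)-3-[2-hydroxy-5-(5,7-dihydroxy-4-oxo-4H-chromen-2-yl)phenyl]-2,3-dihydro-4H-chromen-4-one (CNP0324936.1)
Conditions: H2 (1 atm), 10% Pd/C, EtOAc/MeOH, rt
Reagents that add atoms: none
Why: Palladium-catalysed hydrogenolysis should cleave the six benzyl aryl ethers under neutral conditions that neither epimerise C2/C3 nor reduce the chromone C2=C3 bond or the aryl ketone at 1 atm and room temperature.

**Compound list**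

1 | 3-bromo-4-hydroxybenzaldehyde | O=Cc1ccc(O)c(Br)c1 | starting material
2 | 4-(benzyloxy)-3-bromobenzaldehyde | O=Cc1ccc(OCc2ccccc2)c(Br)c1 | intermediate
3 | 1-[2,4-bis(benzyloxy)-6-hydroxyphenyl]ethan-1-one | CC(=O)c1c(O)cc(OCc2ccccc2)cc1OCc1ccccc1 | starting material
4 | (E)-1-[2,4-bis(benzyloxy)-6-hydroxyphenyl]-3-[4-(benzyloxy)-3-bromophenyl]prop-2-en-1-one | O=C(/C=C/c1ccc(OCc2ccccc2)c(Br)c1)c1c(O)cc(OCc2ccccc2)cc1OCc1ccccc1 | intermediate
5 | 5,7-bis(benzyloxy)-2-[4-(benzyloxy)-3-bromophenyl]-4H-chromen-4-one | O=c1cc(-c2ccc(OCc3ccccc3)c(Br)c2)oc2cc(OCc3ccccc3)cc(OCc3ccccc3)c12 | intermediate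
6 | (2-ethoxy-2-oxoethyl)zinc bromide | CCOC(=O)C[Zn]Br | starting material
7 | ethyl 2-{2-(benzyloxy)-5-[5,7-bis(benzyloxy)-4-oxo-4H-chromen-2-yl]phenyl}acetate | CCOC(=O)Cc1cc(-c2cc(=O)c3c(OCc4ccccc4)cc(OCc4ccccc4)cc3o2)ccc1OCc1ccccc1 | intermediate
8 | 4-(benzyloxy)benzoyl chloride | O=C(Cl)c1ccc(OCc2ccccc2)cc1 | starting material
9 | ethyl 3-[4-(benzyloxy)phenyl]-2-{2-(benzyloxy)-5-[5,7-bis(benzyloxy)-4-oxo-4H-chromen-2-yl]phenyl}-3-oxopropanoate (racemic) | CCOC(=O)C(C(=O)c1ccc(OCc2ccccc2)cc1)c1cc(-c2cc(=O)c3c(OCc4ccccc4)cc(OCc4ccccc4)cc3o2)ccc1OCc1ccccc1 | intermediate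
10 | ethyl (3R)-3-[4-(benzyloxy)phenyl]-2-{2-(benzyloxy)-5-[5,7-bis(benzyloxy)-4-oxo-4H-chromen-2-yl]phenyl}-3-hydroxypropanoate (C2 epimers) | CCOC(=O)C([C@@H](O)c1ccc(OCc2ccccc2)cc1)c1cc(-c2cc(=O)c3c(OCc4ccccc4)cc(OCc4ccccc4)cc3o2)ccc1OCc1ccccc1 | intermediate
11 | (3R)-3-[4-(benzyloxy)phenyl]-2-{2-(benzyloxy)-5-[5,7-bis(benzyloxy)-4-oxo-4H-chromen-2-yl]phenyl}-3-hydroxypropanoic acid (C2 epimers) | OC(=O)C([C@@H](O)c1ccc(OCc2ccccc2)cc1)c1cc(-c2cc(=O)c3c(OCc4ccccc4)cc(OCc4ccccc4)cc3o2)ccc1OCc1ccccc1 | intermediate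
12 | (3S,4R)-4-[4-(benzyloxy)phenyl]-3-{2-(benzyloxy)-5-[5,7-bis(benzyloxy)-4-oxo-4H-chromen-2-yl]phenyl}oxetan-2-one (trans) | O=C1O[C@@H](c2ccc(OCc3ccccc3)cc2)[C@@H]1c1cc(-c2cc(=O)c3c(OCc4ccccc4)cc(OCc4ccccc4)cc3o2)ccc1OCc1ccccc1 | intermediate
13 | 3,5-bis(benzyloxy)phenol | Oc1cc(OCc2ccccc2)cc(OCc2ccccc2)c1 | starting material
14 | 3,5-bis(benzyloxy)-2-bromophenol | Oc1cc(OCc2ccccc2)cc(OCc2ccccc2)c1Br | intermediate
15 | [3,5-bis(benzyloxy)-2-bromophenoxy]trimethylsilane | C[Si](C)(C)Oc1cc(OCc2ccccc2)cc(OCc2ccccc2)c1Br | intermediate (not isolated)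
16 | lithium 3,5-bis(benzyloxy)-2-(trimethylsilyl)phenoxide | [Li+].[O-]c1cc(OCc2ccccc2)cc(OCc2ccccc2)c1[Si](C)(C)C | intermediate (not isolated)
17 | 3,5-bis(benzyloxy)-2-(trimethylsilyl)phenyl trifluoromethanesulfonate | C[Si](C)(C)c1c(OCc2ccccc2)cc(OCc2ccccc2)cc1OS(=O)(=O)C(F)(F)F | intermediate
18 | 3,5-bis(benzyloxy)benzyne | C1(OCc2ccccc2)=CC(OCc2ccccc2)=CC#C1 | intermediate (not isolated)
19 | (2R,3S)-5,7-bis(benzyloxy)-2-[4-(benzyloxy)phenyl]-3-{2-(benzyloxy)-5-[5,7-bis(benzyloxy)-4-oxo-4H-chromen-2-yl]phenyl}chroman-4-one | O=C1c2c(OCc3ccccc3)cc(OCc3ccccc3)cc2O[C@@H](c2ccc(OCc3ccccc3)cc2)[C@@H]1c1cc(-c2cc(=O)c3c(OCc4ccccc4)cc(OCc4ccccc4)cc3o2)ccc1OCc1ccccc1 | intermediate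
20 | (2R,3S)-5,7-dihydroxy-2-(4-hydroxyphenyl)-3-[2-hydroxy-5-(5,7-dihydroxy-4-oxo-4H-chromen-2-yl)phenyl]-2,3-dihydro-4H-chromen-4-one | O=C1c2c(O)cc(O)cc2O[C@@H](c2ccc(O)cc2)[C@@H]1c1cc(-c2cc(=O)c3c(O)cc(O)cc3o2)ccc1O | target

**Step count and risks**

Total steps: 12. Longest linear sequence: 10 (steps 1–8, 11, 12); steps 9–10 form the convergent branch.

Most likely to fail:

1. Step 11 (proposed new method). The weakly nucleophilic lactone oxygen may fail to capture the aryne, which would then be lost to fluoride, to the pyrone carbonyl oxygen or to oligomerisation. Fluoride-induced enolisation/E1cB opening of the lactone or ionisation at C2 could also erode the C2 configuration. Fallback with known chemistry, setting out from 9 and returning at 19: transfer hydrogenation of 9 with the (S,S)-TsDPEN catalyst should give ethyl (2RS,3S)-3-[4-(benzyloxy)phenyl]-2-aryl-3-hydroxypropanoate F1. Mitsunobu etherification with phenol 13 (PPh3, DIAD, THF, 0 °C) inverts the carbinol to ethyl (2RS,3R)-3-[4-(benzyloxy)phenyl]-3-[3,5-bis(benzyloxy)phenoxy]-2-arylpropanoate F2. Neutral ester cleavage (Me3SnOH, 1,2-dichloroethane, 70 °C) gives the (3R)-3-aryloxy acid F3. Intramolecular Friedel–Crafts acylation through the trifluoroacetic mixed anhydride (TFAA, CH2Cl2, 0 °C), ortho to the ether oxygen of the phloroglucinol ring (both ortho positions equivalent), closes the chromanone to 19.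

2. Step 8. During closure under amine base, the p-benzyloxybenzylic C–O bond of the strained lactone may ionise (decarboxylative fragmentation to the stilbene), and the activated α-aryl acid may form a ketene and oligomerise. Fallback, setting out from 11 and returning at 12: 2,2'-dipyridyl disulfide/PPh3 (CH2Cl2, rt) converts the acid, without touching the hydroxyl group, into S-(pyridin-2-yl) (3R)-3-[4-(benzyloxy)phenyl]-2-aryl-3-hydroxypropanethioate F4. Thiophilic activation (AgOTf, 2,6-di-tert-butylpyridine, CH2Cl2, −20 °C) then closes the isolated thioester to 12 under base-free conditions (double-activation lactonisation).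

3. Step 6. Hydride transfer to the hindered, doubly aryl-flanked ketone may be slow, the chromone carbonyl may be reduced competitively, and facial selectivity may be poor. Fallback, setting out from 7 and returning at 11: saponification of 7 gives 2-{2-(benzyloxy)-5-[5,7-bis(benzyloxy)-4-oxo-4H-chromen-2-yl]phenyl}acetic acid F5. Pivaloyl mixed anhydride and lithiated (R)-4-benzyl-2-oxazolidinone give (4R)-4-benzyl-3-(arylacetyl)oxazolidin-2-one F6. An Evans syn-aldol reaction (Bu2BOTf, i-Pr2NEt, CH2Cl2, −78 → 0 °C) with 4-(benzyloxy)benzaldehyde should give (4R)-4-benzyl-3-[(2R,3R)-3-[4-(benzyloxy)phenyl]-2-aryl-3-hydroxypropanoyl]oxazolidin-2-one F7, the auxiliary controlling the carbinol configuration. LiOH/H2O2 then releases 11 as its (2R,3R) epimer, which converges in steps 8 and 11.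

(In F1–F7 "aryl" stands for 2-(benzyloxy)-5-[5,7-bis(benzyloxy)-4-oxo-4H-chromen-2-yl]phenyl.)

**Further compounds**

F1 | step 11 | ethyl (2RS,3S)-3-[4-(benzyloxy)phenyl]-2-{2-(benzyloxy)-5-[5,7-bis(benzyloxy)-4-oxo-4H-chromen-2-yl]phenyl}-3-hydroxypropanoate | CCOC(=O)C([C@H](O)c1ccc(OCc2ccccc2)cc1)c1cc(-c2cc(=O)c3c(OCc4ccccc4)cc(OCc4ccccc4)cc3o2)ccc1OCc1ccccc1
F2 | step 11 | ethyl (2RS,3R)-3-[4-(benzyloxy)phenyl]-3-[3,5-bis(benzyloxy)phenoxy]-2-{2-(benzyloxy)-5-[5,7-bis(benzyloxy)-4-oxo-4H-chromen-2-yl]phenyl}propanoate | CCOC(=O)C([C@@H](Oc1cc(OCc2ccccc2)cc(OCc2ccccc2)c1)c1ccc(OCc2ccccc2)cc1)c1cc(-c2cc(=O)c3c(OCc4ccccc4)cc(OCc4ccccc4)cc3o2)ccc1OCc1ccccc1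
F3 | step 11 | (2RS,3R)-3-[4-(benzyloxy)phenyl]-3-[3,5-bis(benzyloxy)phenoxy]-2-{2-(benzyloxy)-5-[5,7-bis(benzyloxy)-4-oxo-4H-chromen-2-yl]phenyl}propanoic acid | OC(=O)C([C@@H](Oc1cc(OCc2ccccc2)cc(OCc2ccccc2)c1)c1ccc(OCc2ccccc2)cc1)c1cc(-c2cc(=O)c3c(OCc4ccccc4)cc(OCc4ccccc4)cc3o2)ccc1OCc1ccccc1
F4 | step 8 | S-(pyridin-2-yl) (3R)-3-[4-(benzyloxy)phenyl]-2-{2-(benzyloxy)-5-[5,7-bis(benzyloxy)-4-oxo-4H-chromen-2-yl]phenyl}-3-hydroxypropanethioate | O=C(Sc1ccccn1)C([C@@H](O)c1ccc(OCc2ccccc2)cc1)c1cc(-c2cc(=O)c3c(OCc4ccccc4)cc(OCc4ccccc4)cc3o2)ccc1OCc1ccccc1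
F5 | step 6 | 2-{2-(benzyloxy)-5-[5,7-bis(benzyloxy)-4-oxo-4H-chromen-2-yl]phenyl}acetic acid | OC(=O)Cc1cc(-c2cc(=O)c3c(OCc4ccccc4)cc(OCc4ccccc4)cc3o2)ccc1OCc1ccccc1
F6 | step 6 | (4R)-4-benzyl-3-(2-{2-(benzyloxy)-5-[5,7-bis(benzyloxy)-4-oxo-4H-chromen-2-yl]phenyl}acetyl)-1,3-oxazolidin-2-one | O=C(Cc1cc(-c2cc(=O)c3c(OCc4ccccc4)cc(OCc4ccccc4)cc3o2)ccc1OCc1ccccc1)N1[C@H](Cc2ccccc2)COC1=O
F7 | step 6 | (4R)-4-benzyl-3-[(2R,3R)-3-[4-(benzyloxy)phenyl]-2-{2-(benzyloxy)-5-[5,7-bis(benzyloxy)-4-oxo-4H-chromen-2-yl]phenyl}-3-hydroxypropanoyl]-1,3-oxazolidin-2-one | O=C([C@@H]([C@@H](O)c1ccc(OCc2ccccc2)cc1)c1cc(-c2cc(=O)c3c(OCc4ccccc4)cc(OCc4ccccc4)cc3o2)ccc1OCc1ccccc1)N1[C@H](Cc2ccccc2)COC1=O
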